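Assumption: the target has no stereocentre (the carbinol carbon carries two identical CH2OC(O)CHMe2 arms), so it is achiral and no asymmetric step is needed.

**Retrosynthetic overview**
- Target ⇒ 3-(2-methoxy-4-methylphenyl)oxetan-3-ol + isobutyric anhydride. The key bond is a CH2–O(isobutyrate) bond, made by carboxylate opening of the oxetane; the ring oxygen is acylated in the same flask.
- The oxetanol ⇒ (2-methoxy-4-methylphenyl)lithium + oxetan-3-one (1,2-addition); the aryllithium ⇒ 1-bromo-2-methoxy-4-methylbenzene.
- No ring is formed: the arene and the oxetane are bought, and the oxetane is opened in the last step.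

Bought: 1 (also sold as 2-bromo-5-methylanisole), 2, isobutyric anhydride, n-BuLi and Co(salen). Here salen is the dianion of racemic trans-N,N'-bis(3,5-di-tert-butylsalicylidene)cyclohexane-1,2-diamine. The catalyst Co(salen)(O2CiPr), trivalent cobalt, is made beforehand by stirring Co(salen) (divalent cobalt) with isobutyric acid in CH2Cl2 open to air and evaporating.

**Step 1**
Reactants: 1 1-bromo-2-methoxy-4-methylbenzene; 2 oxetan-3-one
Product: 5 3-(2-methoxy-4-methylphenyl)oxetan-3-ol, via aryllithium 3 (not isolated), via lithium oxetanolate 4 (not isolated)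
Conditions: 1 (1.15 equiv), n-BuLi (1.1 equiv), THF, −78 °C, 30 min; then 2 (1.0 equiv), −78 → 0 °C; then H2O
Reagents that add atoms: none
Why: Bromine–lithium exchange puts lithium only on the carbon that bore bromine, and 1,2-addition of the aryllithium to the strained, electrophilic ketone at −78 °C is the standard way to 3-aryloxetan-3-ols; no stereocentre is formed.

**Step 2**
Reactants: 5 3-(2-methoxy-4-methylphenyl)oxetan-3-ol
Product: 7 2-hydroxy-2-(2-methoxy-4-methylphenyl)propane-1,3-diyl bis(2-methylpropanoate), via monoisobutyrate 6 (not isolated)
Conditions: (iPrCO)2O (1.05 equiv), Co(salen)(O2CiPr) (5 mol%), iPrCO2H (10 mol%), iPr2NEt (10 mol%), MTBE, 45 °C, 24 h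
Reagents that add atoms: isobutyric anhydride, CC(C)C(=O)OC(=O)C(C)C
Why: Proposed new method: a cobalt-salen carboxylate relay inserts one oxetane C–O bond into the anhydride — the Lewis-acidic trivalent cobalt binds the oxetane oxygen of 5, isobutyrate delivered by a second cobalt centre or by the ammonium salt opens the strained ring (about 107 kJ/mol) by SN2 attack at one of the two equivalent CH2 groups to give monoester 6, and the anhydride then acylates the freed primary oxygen and returns isobutyrate, so the cycle turns over with no co-product and all atoms of 5 and of the anhydride end up in 7; the hindered tertiary benzylic OH should be neither acylated (no acyl-transfer catalyst) nor ionised (carboxylate-buffered, no strong acid), and no stereocentre arises; closest known reaction types are salen-cobalt-catalysed addition of carboxylic acids to epoxides, salen-metal-catalysed alternating ring-opening copolymerisation of epoxides with cyclic anhydrides (the same alkoxide/anhydride/carboxylate cycle) and salen-cobalt-catalysed intramolecular opening of oxetanes by alcohols, none of which has been shown as a single intermolecular insertion of an oxetane into an acyclic anhydride, nor on a 3-aryloxetan-3-ol with a free tertiary OH.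

**Compound list**
1 | 1-bromo-2-methoxy-4-methylbenzene (achiral) | COc1cc(C)ccc1Br | starting material
2 | oxetan-3-one (achiral) | O=C1COC1 | starting material
3 | (2-methoxy-4-methylphenyl)lithium (achiral) | COc1cc(C)ccc1[Li] | intermediate
4 | lithium 3-(2-methoxy-4-methylphenyl)oxetan-3-olate (achiral) | COc1cc(C)ccc1C1(O[Li])COC1 | intermediate
5 | 3-(2-methoxy-4-methylphenyl)oxetan-3-ol (achiral) | COc1cc(C)ccc1C1(O)COC1 | intermediate
6 | 2,3-dihydroxy-2-(2-methoxy-4-methylphenyl)propyl 2-methylpropanoate (racemic, one stereocentre) | COc1cc(C)ccc1C(O)(CO)COC(=O)C(C)C | intermediate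
7 | 2-hydroxy-2-(2-methoxy-4-methylphenyl)propane-1,3-diyl bis(2-methylpropanoate) (achiral) | COc1cc(C)ccc1C(O)(COC(=O)C(C)C)COC(=O)C(C)C | target

**Step count and risks**
Total steps: 2. Longest linear sequence: 2 (1 → 5 → 7).

The route has only two steps, so step 2 is entered twice, once for each of its two in-flask events. In order of risk:

1. Step 2, ring-opening event 5 → 6 (the proposed new method). The cobalt-held isobutyrate may be too weak a nucleophile for the neopentyl-type oxetane CH2 at 45 °C, so 5 is returned. Forcing the reaction (toluene, 70 °C) may start to acylate or ionise the electron-rich tertiary benzylic alcohol. The fallback uses known chemistry only, sets out from 3 (made from 1 as in step 1) and comes back at 7. Aryllithium 3 is added at −78 °C in THF to 1,3-dichloroacetone to give lithium 1,3-dichloro-2-(2-methoxy-4-methylphenyl)propan-2-olate F1. This is quenched cold with AcOH to 1,3-dichloro-2-(2-methoxy-4-methylphenyl)propan-2-ol F2. Heating F2 with CsO2CCHMe2 (2.5 equiv) and iPrCO2H (0.5 equiv) in DMF at 80 °C exchanges both chlorides for isobutyrate by the halohydrin–epoxide relay familiar from double azole substitution of such aryl dichlorohydrins. F2 closes to racemic 2-(chloromethyl)-2-(2-methoxy-4-methylphenyl)oxirane F3. Isobutyrate opens F3 at its ring CH2 to racemic 3-chloro-2-hydroxy-2-(2-methoxy-4-methylphenyl)propyl 2-methylpropanoate F4. F4 closes again to racemic [2-(2-methoxy-4-methylphenyl)oxiran-2-yl]methyl 2-methylpropanoate F5, and a second opening at the ring CH2 gives 7.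

2. Step 1, addition of 3 to 2. Oxetan-3-one is volatile, enolisable and prone to oligomerise, so 3 may act partly as a base and the yield of 5 may be poor. The fallback sets out from 3 and comes back at 7, avoiding the oxetane altogether. Aryllithium 3 is added at −78 °C to 2,2-dimethyl-1,3-dioxan-5-one to give lithium 5-(2-methoxy-4-methylphenyl)-2,2-dimethyl-1,3-dioxan-5-olate F6. Water work-up gives 5-(2-methoxy-4-methylphenyl)-2,2-dimethyl-1,3-dioxan-5-ol F7. Aqueous AcOH (80%) at 40 °C removes the acetonide to give 2-(2-methoxy-4-methylphenyl)propane-1,2,3-triol F8. Isobutyryl chloride (2.05 equiv) with 2,4,6-collidine in CH2Cl2 at −40 → 0 °C acylates only the two primary hydroxyls and gives 7.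

3. Step 2, acyl-transfer event 6 → 7. Without an acyl-transfer catalyst the anhydride may acylate the primary OH of 6 too slowly, so 6 accumulates. Pushing it may bring on O-acylation of the tertiary alcohol and a triester. The fallback sets out from 6 and comes back at 7 (it makes no new compound, F0). The opening is run with isobutyric acid (1.1 equiv) in place of the anhydride so that 6 is isolated. The primary OH of 6 is then acylated with isobutyric anhydride (1.2 equiv) and immobilised Candida antarctica lipase B in MTBE at 30 °C; the enzyme acylates primary alcohols and does not accept tertiary ones.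

**Further compounds**
F1 | step 2 | lithium 1,3-dichloro-2-(2-methoxy-4-methylphenyl)propan-2-olate (achiral) | COc1cc(C)ccc1C(O[Li])(CCl)CCl
F2 | step 2 | 1,3-dichloro-2-(2-methoxy-4-methylphenyl)propan-2-ol (achiral) | COc1cc(C)ccc1C(O)(CCl)CCl
F3 | step 2 | 2-(chloromethyl)-2-(2-methoxy-4-methylphenyl)oxirane (racemic) | COc1cc(C)ccc1C1(CCl)CO1
F4 | step 2 | 3-chloro-2-hydroxy-2-(2-methoxy-4-methylphenyl)propyl 2-methylpropanoate (racemic) | COc1cc(C)ccc1C(O)(CCl)COC(=O)C(C)C
F5 | step 2 | [2-(2-methoxy-4-methylphenyl)oxiran-2-yl]methyl 2-methylpropanoate (racemic) | COc1cc(C)ccc1C1(COC(=O)C(C)C)CO1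
F6 | step 1 | lithium 5-(2-methoxy-4-methylphenyl)-2,2-dimethyl-1,3-dioxan-5-olate (achiral) | COc1cc(C)ccc1C1(O[Li])COC(C)(C)OC1
F7 | step 1 | 5-(2-methoxy-4-methylphenyl)-2,2-dimethyl-1,3-dioxan-5-ol (achiral) | COc1cc(C)ccc1C1(O)COC(C)(C)OC1
F8 | step 1 | 2-(2-methoxy-4-methylphenyl)propane-1,2,3-triol (achiral) | COc1cc(C)ccc1C(O)(CO)CO
F0 | step 2 | none | none
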